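**Strategy.** Everything rests on reading ring B, the 3(2H)-furanone (O–C3=C2–C1(=O)–C10, germacrane numbering), as a cyclised α′-hydroxy ynone: C10–C1 is a tertiary α-hydroxy acid and C2–C3 a terminal alkyne. In the key step the lithium acetylide of a (Z)-enyne carbinol (C2–C7, C15) attacks a lactic-acid-derived dioxolanone (C1, C9, C10, C14, prenyl-masked C8). Acyl substitution forms C1–C2 and unmasks the C10 hydroxyl, whose 5-endo-dig addition forms O–C3, uniting both halves as ring B. Ring C then comes from ring-closing metathesis, ring A from a chromium-mediated Barbier macrocyclisation at C7–C8, and the C8 ester from Mitsunobu inversion.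

Key step: step 6

Remark: atoms carry germacrane numbers (C1 furanone C=O, C2 furanone CH, C3 furanone O–C=, C4=C5 ring alkene, C6 lactone O–CH, C7, C8 ester CH, C9 CH2, C10 quaternary C–O, C11–C13 methylene-lactone carbons, C14 and C15 the methyls on C10 and C4); ring A is the ten-membered carbocycle, ring B the furanone, ring C the lactone; divinylzinc is assumed to be on hand as a salt-free stock solution made beforehand from vinylmagnesium bromide and ZnCl2.

Step 1
Reactants: 1 (R)-lactic acid; 2 pivalaldehyde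
Product: 3 (2R,5R)-2-tert-butyl-5-methyl-1,3-dioxolan-4-one (cis)
Conditions: p-TsOH (cat.), H2SO4 (cat.), pentane, reflux, Dean–Stark; crystallisation from Et2O/pentane, −78 °C
Reagents that add atoms: none
Why: Acid-catalysed acetalisation of the α-hydroxy acid (first stage of the self-regeneration-of-stereocentres protocol) should give mainly the cis-dioxolanone, the acetal carbon being set cis to the methyl group under equilibrating conditions and the isomer being purified by cold crystallisation.

Step 2
Reactants: 3; 4 prenyl bromide (1-bromo-3-methylbut-2-ene)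
Product: 6 (2R,5S)-2-tert-butyl-5-methyl-5-(3-methylbut-2-en-1-yl)-1,3-dioxolan-4-one, via lithium enolate 5 (not isolated)
Conditions: LiN(iPr)2, THF, −78 °C; then 4, −78 → −30 °C
Reagents that add atoms: none
Why: Seebach alkylation, in which the planar enolate keeps only the tert-butyl acetal centre and the allylic bromide enters anti to tert-butyl, so the quaternary carbon (C10 of the target) should form with overall retention in the S configuration.

Step 3
Reactants: 7 (2Z)-3-methylpent-2-en-4-yn-1-ol
Product: 8 (2Z)-3-methylpent-2-en-4-ynal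
Conditions: MnO2, CH2Cl2, 0 °C → rt, dark; used as a solution
Reagents that add atoms: none
Why: Allylic oxidation with MnO2 is neutral and chemoselective, so the Z double bond and the terminal alkyne should survive.

Step 4
Reactants: 8
Product: 9 (3S,4Z)-5-methylhepta-1,4-dien-6-yn-3-ol
Conditions: Zn(CH=CH2)2, (−)-DAIB (10 mol%), toluene, −20 → 0 °C; aq. work-up
Reagents that add atoms: divinylzinc, C=C[Zn]C=C
Why: Amino-alcohol-catalysed diorganozinc addition to an enal is 1,2-selective and (−)-DAIB should deliver the vinyl group to the Si face, setting the carbinol as S (the later 6R centre), while the alkyne C–H is not metallated by the diorganozinc at this temperature.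

Step 5
Reactants: 9
Product: 10 triethyl{[(3S,4Z)-5-methylhepta-1,4-dien-6-yn-3-yl]oxy}silane
Conditions: TESCl, imidazole, CH2Cl2, 0 °C
Reagents that add atoms: chlorotriethylsilane (TESCl), CC[Si](Cl)(CC)CC
Why: Standard silylation caps O6 as a base-stable ether, so that only the alkyne is deprotonated in step 6 and O6 cannot compete in the furanone-forming cyclisation.

Step 6
Reactants: 10; 6
Product: 14 (2S)-2-methyl-2-(3-methylbut-2-en-1-yl)-5-[(2Z,4S)-4-(triethylsilyloxy)hexa-2,5-dien-2-yl]furan-3(2H)-one, via lithium acetylide 11 (not isolated), via tetrahedral lithium alkoxide 12 (not isolated), via α′-hydroxy ynone 13 (not isolated)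
Conditions: n-BuLi, THF, −78 °C; then 6, −78 → −30 °C; AcOH, −78 °C; then Et2NH, EtOH, rt
Reagents that add atoms: none
Why: n-BuLi deprotonates only the terminal alkyne of 10, and acetylide 11 attacks the single electrophilic carbonyl of 6, an acylal-activated lactone, so C1–C2 forms by nucleophilic acyl substitution; the closest known reaction type is the addition of organolithiums to 1,3-dioxolan-4-ones to give α-hydroxy ketones. The tetrahedral alkoxide 12 persists at low temperature, which blocks a second addition, and on protonation it collapses with loss of pivalaldehyde to ynone 13, the dioxolanone having served both as protecting group for the tertiary hydroxyl and as activating group for the carboxyl. Et2NH in EtOH then promotes conjugate addition of the freed C10 hydroxyl to C3, a 5-endo-dig closure that is the standard passage from α′-hydroxy ynones to 3(2H)-furanones and forms O–C3 and ring B. No stereocentre is created, since C10 comes unchanged from 6 and C6 from 10, and nothing in the sequence should isomerise the Z-C4=C5 bond. The step needs mono-addition, secured by the stability of 12 and equimolar acetylide, and cyclisation by the C10 hydroxyl alone, secured by the TES ether on O6, whose free hydroxyl would otherwise close a furan by 5-exo attack on the same ynone carbon.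

Step 7
Reactants: 14
Product: 15 (2S)-5-[(2Z,4S)-4-hydroxyhexa-2,5-dien-2-yl]-2-methyl-2-(3-methylbut-2-en-1-yl)furan-3(2H)-one
Conditions: TBAF, AcOH (1:1), THF, 0 °C
Reagents that add atoms: none
Why: Buffered fluoride desilylation should remove the secondary TES ether without acid, avoiding ionisation of the bis-allylic carbinol and leaving every stereocentre untouched.

Step 8
Reactants: 15; 16 2-(bromomethyl)prop-2-enoic acid
Product: 17 (3S,4Z)-5-[(5S)-5-methyl-5-(3-methylbut-2-en-1-yl)-4-oxo-4,5-dihydrofuran-2-yl]hexa-1,4-dien-3-yl 2-(bromomethyl)prop-2-enoate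
Conditions: DIC, DMAP (cat.), CH2Cl2, −20 → 0 °C
Reagents that add atoms: none
Why: Steglich esterification acylates O6 with retention at C6, and low temperature with only catalytic DMAP should keep the allylic bromide intact.

Step 9
Reactants: 17
Product: 18 (5R)-3-(bromomethyl)-5-{(1Z)-2-[(5S)-5-methyl-5-(3-methylbut-2-en-1-yl)-4-oxo-4,5-dihydrofuran-2-yl]prop-1-en-1-yl}furan-2(5H)-one
Conditions: second-generation Hoveyda–Grubbs catalyst RuCl2(H2IMes)(=CH–C6H4-2-OiPr) (5 mol%), toluene (5 mM), 80 °C
Reagents that add atoms: none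
Why: Ring-closing metathesis between the C6 vinyl group and the acrylate should close the five-membered butenolide (C7=C11) with loss of ethylene, the trisubstituted prenyl and C4=C5 alkenes and the furanone alkene being too hindered or electron-poor to compete and C6 being unaffected.

Step 10
Reactants: 18
Product: 20 {(2S)-5-[(1Z)-1-[(2R)-4-(bromomethyl)-5-oxo-2,5-dihydrofuran-2-yl]prop-1-en-2-yl]-2-methyl-3-oxo-2,3-dihydrofuran-2-yl}acetaldehyde, via vicinal diol 19 (not isolated)
Conditions: OsO4 (2 mol%), NaIO4, 2,6-lutidine, 1,4-dioxane/H2O (3:1), rt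
Reagents that add atoms: osmium tetroxide, O=[Os](=O)(=O)=O; sodium periodate, [Na+].[O-]I(=O)(=O)=O
Why: Lemieux–Johnson cleavage, in which OsO4 should dihydroxylate only the electron-rich unconjugated prenyl alkene and NaIO4 cleaves the diol in situ to the C8 aldehyde, the other three alkenes being deactivated by conjugation and 2,6-lutidine keeping the medium near neutral.

Step 11
Reactants: 20
Product: 22 (3aR,4S,6S,10Z,11aR)-4-hydroxy-6,10-dimethyl-3-methylidene-3,3a,4,5,6,11a-hexahydro-6,9-epoxycyclodeca[b]furan-2,7-dione (8S alcohol in germacrane numbering), via allylchromium dichloride 21 (not isolated)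
Conditions: CrCl2 (8 equiv), THF, rt, slow addition of 20 (final 2 mM); aq. work-up
Reagents that add atoms: none
Why: Nozaki–Hiyama-type Barbier allylation, in which CrCl2 inserts into the allylic C–Br bond and the allylchromium adds through its γ-carbon C7 to the tethered aldehyde in a Zimmerman–Traxler chair, on the butenolide face anti to the C5 substituent of C6 (trans-fused lactone, 7R) and with the aldehyde chain equatorial to the ring-locked E allyl unit (anti addition, 8S), closing ring A and unveiling the exocyclic methylene of ring C.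

Step 12
Reactants: 22; 23 isovaleric acid (3-methylbutanoic acid)
Product: 24 (3aR,4R,6S,10Z,11aR)-6,10-dimethyl-3-methylidene-2,7-dioxo-2,3,3a,4,5,6,7,11a-octahydro-6,9-epoxycyclodeca[b]furan-4-yl 3-methylbutanoate (target)
Conditions: PPh3, DIAD, toluene, 0 °C → rt
Reagents that add atoms: none
Why: Mitsunobu esterification should displace the phosphonium-activated C8 hydroxyl by isovalerate with SN2 inversion, turning the 8S alcohol into the 8R ester under neutral conditions that spare the α-methylene lactone.

**Compound list**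

1 | (R)-lactic acid, (2R)-2-hydroxypropanoic acid | C[C@@H](O)C(=O)O | starting material
2 | pivalaldehyde, 2,2-dimethylpropanal | CC(C)(C)C=O | starting material
3 | (2R,5R)-2-tert-butyl-5-methyl-1,3-dioxolan-4-one (cis) | C[C@H]1O[C@@H](C(C)(C)C)OC1=O | intermediate
4 | prenyl bromide, 1-bromo-3-methylbut-2-ene | CC(C)=CCBr | starting material
5 | lithium (2R)-2-tert-butyl-5-methyl-1,3-dioxol-4-olate (enolate of 3) | CC1=C(O[Li])O[C@H](C(C)(C)C)O1 | intermediate
6 | (2R,5S)-2-tert-butyl-5-methyl-5-(3-methylbut-2-en-1-yl)-1,3-dioxolan-4-one | C[C@@]1(CC=C(C)C)O[C@@H](C(C)(C)C)OC1=O | intermediate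
7 | (2Z)-3-methylpent-2-en-4-yn-1-ol | C#C/C(C)=C\CO | starting material
8 | (2Z)-3-methylpent-2-en-4-ynal | C#C/C(C)=C\C=O | intermediate
9 | (3S,4Z)-5-methylhepta-1,4-dien-6-yn-3-ol | C#C/C(C)=C\[C@@H](O)C=C | intermediate
10 | triethyl{[(3S,4Z)-5-methylhepta-1,4-dien-6-yn-3-yl]oxy}silane | C#C/C(C)=C\[C@@H](O[Si](CC)(CC)CC)C=C | intermediate
11 | lithium acetylide of 10 | [Li]C#C/C(C)=C\[C@@H](O[Si](CC)(CC)CC)C=C | intermediate
12 | lithium (2R,5S)-2-tert-butyl-5-methyl-5-(3-methylbut-2-en-1-yl)-4-[(3Z,5S)-3-methyl-5-(triethylsilyloxy)hepta-3,6-dien-1-yn-1-yl]-1,3-dioxolan-4-olate (both configurations at the new hemiketal carbon) | CC(C)=CC[C@]1(C)O[C@@H](C(C)(C)C)OC1(O[Li])C#C/C(C)=C\[C@@H](O[Si](CC)(CC)CC)C=C | intermediate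
13 | (3S,4Z,9S)-9-hydroxy-5,9,12-trimethyl-3-(triethylsilyloxy)trideca-1,4,11-trien-6-yn-8-one | CC(C)=CC[C@](C)(O)C(=O)C#C/C(C)=C\[C@@H](O[Si](CC)(CC)CC)C=C | intermediate
14 | (2S)-2-methyl-2-(3-methylbut-2-en-1-yl)-5-[(2Z,4S)-4-(triethylsilyloxy)hexa-2,5-dien-2-yl]furan-3(2H)-one | C=C[C@H](O[Si](CC)(CC)CC)/C=C(/C)C1=CC(=O)[C@](C)(CC=C(C)C)O1 | intermediate
15 | (2S)-5-[(2Z,4S)-4-hydroxyhexa-2,5-dien-2-yl]-2-methyl-2-(3-methylbut-2-en-1-yl)furan-3(2H)-one | C=C[C@H](O)/C=C(/C)C1=CC(=O)[C@](C)(CC=C(C)C)O1 | intermediate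
16 | 2-(bromomethyl)prop-2-enoic acid | C=C(CBr)C(=O)O | starting material
17 | (3S,4Z)-5-[(5S)-5-methyl-5-(3-methylbut-2-en-1-yl)-4-oxo-4,5-dihydrofuran-2-yl]hexa-1,4-dien-3-yl 2-(bromomethyl)prop-2-enoate | C=C[C@H](OC(=O)C(=C)CBr)/C=C(/C)C1=CC(=O)[C@](C)(CC=C(C)C)O1 | intermediate
18 | (5R)-3-(bromomethyl)-5-{(1Z)-2-[(5S)-5-methyl-5-(3-methylbut-2-en-1-yl)-4-oxo-4,5-dihydrofuran-2-yl]prop-1-en-1-yl}furan-2(5H)-one | O=C1O[C@H](/C=C(/C)C2=CC(=O)[C@](C)(CC=C(C)C)O2)C=C1CBr | intermediate
19 | (5R)-3-(bromomethyl)-5-{(1Z)-2-[(5S)-5-(2,3-dihydroxy-3-methylbutyl)-5-methyl-4-oxo-4,5-dihydrofuran-2-yl]prop-1-en-1-yl}furan-2(5H)-one (both configurations at the secondary carbinol) | O=C1O[C@H](/C=C(/C)C2=CC(=O)[C@](C)(CC(O)C(C)(C)O)O2)C=C1CBr | intermediate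
20 | {(2S)-5-[(1Z)-1-[(2R)-4-(bromomethyl)-5-oxo-2,5-dihydrofuran-2-yl]prop-1-en-2-yl]-2-methyl-3-oxo-2,3-dihydrofuran-2-yl}acetaldehyde | O=C1O[C@H](/C=C(/C)C2=CC(=O)[C@](C)(CC=O)O2)C=C1CBr | intermediate
21 | allylchromium dichloride from 20 (CrCl2 unit on the former CH2Br carbon C13) | O=C1O[C@H](/C=C(/C)C2=CC(=O)[C@](C)(CC=O)O2)C=C1C[Cr](Cl)Cl | intermediate
22 | (3aR,4S,6S,10Z,11aR)-4-hydroxy-6,10-dimethyl-3-methylidene-3,3a,4,5,6,11a-hexahydro-6,9-epoxycyclodeca[b]furan-2,7-dione (6R,7R,8S,10S in germacrane numbering) | C=C1C(=O)O[C@@H]2/C=C(/C)C3=CC(=O)[C@](C)(C[C@H](O)[C@@H]12)O3 | intermediate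
23 | isovaleric acid, 3-methylbutanoic acid | CC(C)CC(=O)O | starting material
24 | (3aR,4R,6S,10Z,11aR)-6,10-dimethyl-3-methylidene-2,7-dioxo-2,3,3a,4,5,6,7,11a-octahydro-6,9-epoxycyclodeca[b]furan-4-yl 3-methylbutanoate (6R,7R,8R,10S in germacrane numbering) | C=C1C(=O)O[C@@H]2/C=C(/C)C3=CC(=O)[C@](C)(C[C@@H](OC(=O)CC(C)C)[C@@H]12)O3 | target

**Totals.** Total step count: 12. Longest linear sequence: 10 steps (7 to 24, steps 3 to 12); the dioxolanone branch (1 to 6) adds 2 steps.

**Steps most likely to fail, with fallbacks**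

Step 11. Closure of the strained bicyclic ring A/B may be slow, so that intermolecular allylation or protodebromination wins. The facial course at C7 or the chair preference at C8 may also be eroded by the short tether. The fallback replaces the closed chromium transition state by a Lewis-acid-triggered open one (intramolecular Hosomi–Sakurai reaction). It sets out from 18: hexamethyldisilane with Pd(dba)2 (cat.) should convert the allylic bromide into the allylsilane (5R)-5-{(1Z)-2-[(5S)-5-methyl-5-(3-methylbut-2-en-1-yl)-4-oxo-4,5-dihydrofuran-2-yl]prop-1-en-1-yl}-3-[(trimethylsilyl)methyl]furan-2(5H)-one F1. Lemieux–Johnson cleavage as in step 10 should then give the aldehyde {(2S)-2-methyl-3-oxo-5-[(1Z)-1-{(2R)-5-oxo-4-[(trimethylsilyl)methyl]-2,5-dihydrofuran-2-yl}prop-1-en-2-yl]-2,3-dihydrofuran-2-yl}acetaldehyde F2. BF3·OEt2 in CH2Cl2 at −78 °C should close ring A through an antiperiplanar open transition state, which is expected to favour the 8R alcohol (3aR,4R,6S,10Z,11aR)-4-hydroxy-6,10-dimethyl-3-methylidene-3,3a,4,5,6,11a-hexahydro-6,9-epoxycyclodeca[b]furan-2,7-dione F3. Acylation with isovaleric anhydride and DMAP brings the sequence back to the route at 24; any 8S alcohol formed is 22 itself.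

Step 12. The rear side of C8 is shielded by the ring, so elimination toward a C7=C8 or C8=C9 alkene, or conjugate addition of the phosphine to the methylene lactone, may outrun substitution. The fallback inverts C8 by oxidation and reduction instead of displacement. It sets out from 22: Dess–Martin periodinane (NaHCO3, CH2Cl2) should give the C8 ketone (3aS,6S,10Z,11aR)-6,10-dimethyl-3-methylidene-3,3a,5,6-tetrahydro-6,9-epoxycyclodeca[b]furan-2,4,7(11aH)-trione F4. Luche reduction (NaBH4, CeCl3·7H2O, MeOH, −78 °C) should deliver hydride from the exposed face opposite the lactone, giving the 8R alcohol F3 described above. Acylation with isovaleric anhydride and DMAP returns to the route at 24.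

Step 10. Osmylation may also touch the conjugated C4=C5 alkene, the allylic bromide may be lost by hydrolysis in the aqueous medium, or the new aldehyde may undergo base-induced β-elimination that opens ring B. The fallback is an anhydrous two-stage cleavage through an epoxide. It sets out from 18: mCPBA (NaHCO3, CH2Cl2, 0 °C) should epoxidise only the nucleophilic prenyl alkene to (5R)-3-(bromomethyl)-5-{(1Z)-2-[(5S)-5-[(3,3-dimethyloxiran-2-yl)methyl]-5-methyl-4-oxo-4,5-dihydrofuran-2-yl]prop-1-en-1-yl}furan-2(5H)-one F5. Periodic acid (H5IO6, THF/Et2O, 0 °C) should then cleave it to the aldehyde, returning to the route at 20.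

Further compounds
F1 | step 11 | (5R)-5-{(1Z)-2-[(5S)-5-methyl-5-(3-methylbut-2-en-1-yl)-4-oxo-4,5-dihydrofuran-2-yl]prop-1-en-1-yl}-3-[(trimethylsilyl)methyl]furan-2(5H)-one | O=C1O[C@H](/C=C(/C)C2=CC(=O)[C@](C)(CC=C(C)C)O2)C=C1C[Si](C)(C)C
F2 | step 11 | {(2S)-2-methyl-3-oxo-5-[(1Z)-1-{(2R)-5-oxo-4-[(trimethylsilyl)methyl]-2,5-dihydrofuran-2-yl}prop-1-en-2-yl]-2,3-dihydrofuran-2-yl}acetaldehyde | O=C1O[C@H](/C=C(/C)C2=CC(=O)[C@](C)(CC=O)O2)C=C1C[Si](C)(C)C
F3 | step 11 | (3aR,4R,6S,10Z,11aR)-4-hydroxy-6,10-dimethyl-3-methylidene-3,3a,4,5,6,11a-hexahydro-6,9-epoxycyclodeca[b]furan-2,7-dione (C8 epimer of 22) | C=C1C(=O)O[C@@H]2/C=C(/C)C3=CC(=O)[C@](C)(C[C@@H](O)[C@@H]12)O3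
F4 | step 12 | (3aS,6S,10Z,11aR)-6,10-dimethyl-3-methylidene-3,3a,5,6-tetrahydro-6,9-epoxycyclodeca[b]furan-2,4,7(11aH)-trione (C8 ketone of 22) | C=C1C(=O)O[C@@H]2/C=C(/C)C3=CC(=O)[C@](C)(CC(=O)[C@@H]12)O3
F5 | step 10 | (5R)-3-(bromomethyl)-5-{(1Z)-2-[(5S)-5-[(3,3-dimethyloxiran-2-yl)methyl]-5-methyl-4-oxo-4,5-dihydrofuran-2-yl]prop-1-en-1-yl}furan-2(5H)-one (both epoxide configurations) | O=C1O[C@H](/C=C(/C)C2=CC(=O)[C@](C)(CC3OC3(C)C)O2)C=C1CBr
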